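Numbering (germacrane): C1–C10 form the ten-membered ring, C11/C12/C13 are the lactone α-carbon, carbonyl and exocyclic CH2, C14 is the methyl on C10, and C15 is the CH2OH on C4.
Retrosynthesis: remove the two O-silyl groups, the epoxide oxygen on C1/C10 and the C8 ester, then open the lactone at O–C12. Cutting C11–C12 and C6–C7 together unzips both rings to CO2 and one acyclic allenyl (Z)-enal. That chain is cut at C7–C8 (allenyl transfer to an aldehyde) and at C3–C4 (vinyl iodide + aldehyde), giving fragment A (C4, C5, C6, C15) and fragment B (C1–C3, C8–C10, C14).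
Enabling feature: the five-membered ring O–C6–C7–C11(=C13)–C12 shares its C6–C7 edge with the carbocycle. C13=C11–C7 is therefore the imprint of a terminal allene C7=C11=C13, C12 is CO2 bound to the central allene carbon, and the C6 carbinol is an aldehyde attacked at C7 by the resulting allyl-metal.
Forward order: A and B take three steps each and are joined at C3–C4; the allene is added at C8; one nickel-mediated operation then closes the ten-membered ring and delivers the lactone ring; ester, epoxide ring and desilylation follow.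
Stereochemistry: 4Z comes from trans-hydroalumination and 1(10)E from syn-carboalumination. C3 is set by a ligand-controlled chromium addition and C8 by a chiral boron reagent. C6/C7 are set in the key step (anti transition state, relay from C8), and C1/C10 by peripheral epoxidation of the macrocycle.

Key step: step 14

Assumption: the facial sense of the chiral controllers in steps 7 and 11 is assigned by analogy with their behaviour toward simple aldehydes; if either proves opposite, its mirror image is used.

Step 1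
Reactants: 1 but-2-yne-1,4-diol
Product: 2 4-(tert-butyldimethylsilyloxy)but-2-yn-1-ol
Conditions: 1 (3 equiv), TBSCl (1 equiv), imidazole, THF–DMF, 0 °C
Reagents that add atoms: tert-butyldimethylsilyl chloride, CC(C)(C)[Si](C)(C)Cl
Why: Monosilylation of the symmetrical diol used in excess (silyl ether formation) leaves one propargylic hydroxyl free to direct step 2.

Step 2
Reactants: 2 4-(tert-butyldimethylsilyloxy)but-2-yn-1-ol
Product: 4 (Z)-4-(tert-butyldimethylsilyloxy)-3-iodobut-2-en-1-ol, via cyclic alkenylaluminate 3 (not isolated)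
Conditions: NaAlH2(OCH2CH2OMe)2, THF, 0 °C; then I2, −78 °C
Reagents that add atoms: iodine, II
Why: Hydroxyl-directed trans-hydroalumination of the propargylic alcohol places aluminium on the distal alkyne carbon (future C4) inside a five-membered ring, and iodinolysis with retention gives the Z-iodide, which fixes C6 cis to the future C3 (4Z).

Step 3
Reactants: 4 (Z)-4-(tert-butyldimethylsilyloxy)-3-iodobut-2-en-1-ol
Product: 5 fragment A (Z)-4-(tert-butyldimethylsilyloxy)-3-iodo-1-(triethylsilyloxy)but-2-ene
Conditions: TESCl, imidazole, CH2Cl2, 0 °C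
Reagents that add atoms: triethylsilyl chloride, CC[Si](Cl)(CC)CC
Why: Silylation masks the C6 hydroxyl as a primary TES ether that step 13 can later oxidise selectively.

Step 4
Reactants: 6 but-3-yn-1-ol
Product: 7 1-[(but-3-yn-1-yloxy)methyl]-4-methoxybenzene
Conditions: NaH, PMBCl, Bu4NI (cat.), THF–DMF, 0 °C to rt
Reagents that add atoms: 4-methoxybenzyl chloride, COc1ccc(CCl)cc1
Why: Williamson etherification gives a C8 protecting group that tolerates organoaluminium and organochromium reagents and is removed oxidatively beside silyl ethers.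

Step 5
Reactants: 7 1-[(but-3-yn-1-yloxy)methyl]-4-methoxybenzene
Product: 10 (E)-6-(4-methoxybenzyloxy)-4-methylhex-3-en-1-ol, via alkenyldimethylalane 8 (not isolated), via lithium alkenylalanate 9 (not isolated)
Conditions: Me3Al, Cp2ZrCl2 (20 mol %), CH2Cl2, 0 °C to rt; volatiles removed; n-BuLi, hexane–THF, −78 to 0 °C; ethylene oxide, 0 °C to rt
Reagents that add atoms: trimethylaluminium, C[Al](C)C; ethylene oxide, C1CO1
Why: Zirconium-catalysed syn-carboalumination (Negishi carboalumination) sets the E-trisubstituted C1=C10 olefin with the methyl on C10, and the derived alanate opens ethylene oxide with retention of geometry to add C2 and C3.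

Step 6
Reactants: 10 (E)-6-(4-methoxybenzyloxy)-4-methylhex-3-en-1-ol
Product: 11 fragment B (E)-6-(4-methoxybenzyloxy)-4-methylhex-3-enal
Conditions: Dess–Martin periodinane, NaHCO3, CH2Cl2, 0 °C, used at once
Reagents that add atoms: none
Why: Dess–Martin oxidation under buffered neutral conditions gives the β,γ-unsaturated aldehyde without moving the olefin into conjugation.

Step 7
Reactants: 5 fragment A vinyl iodide; 11 fragment B aldehyde
Product: 12 (2Z,4S,6E)-3-[(tert-butyldimethylsilyloxy)methyl]-9-(4-methoxybenzyloxy)-7-methyl-1-(triethylsilyloxy)nona-2,6-dien-4-ol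
Conditions: CrCl2 (3 equiv), NiCl2 (2 mol %), (R)-N-[2-(4-isopropyl-4,5-dihydrooxazol-2-yl)-6-methylphenyl]methanesulfonamide (3.3 equiv), Et3N, THF, rt
Reagents that add atoms: none
Why: The Nozaki–Hiyama–Kishi reaction converts the iodide with retention of geometry into an alkenylchromium that adds to the enolisable aldehyde without base, and the chromium-bound chiral sulfonamide directs attack to the Re face of C3 to set 3S.

Step 8
Reactants: 12 the (4S)-allylic alcohol
Product: 13 4-O-tert-butyldimethylsilyl ether of 12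
Conditions: TBSOTf, 2,6-lutidine, CH2Cl2, −78 °C
Reagents that add atoms: tert-butyldimethylsilyl triflate, CC(C)(C)[Si](C)(C)OS(=O)(=O)C(F)(F)F
Why: Silylation with the triflate protects the hindered secondary C3 hydroxyl, which also prevents later furan formation from the Z-γ-oxy enal.

Step 9
Reactants: 13 4-O-tert-butyldimethylsilyl ether of 12
Product: 14 (3E,6S,7Z)-6-(tert-butyldimethylsilyloxy)-7-[(tert-butyldimethylsilyloxy)methyl]-3-methyl-9-(triethylsilyloxy)nona-3,7-dien-1-ol
Conditions: DDQ, CH2Cl2–pH 7 buffer, 0 °C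
Reagents that add atoms: none
Why: Oxidative cleavage of the electron-rich 4-methoxybenzyl ether by DDQ frees only the C8 hydroxyl and leaves silyl ethers and olefins untouched.

Step 10
Reactants: 14 the primary alcohol
Product: 15 (3E,6S,7Z)-6-(tert-butyldimethylsilyloxy)-7-[(tert-butyldimethylsilyloxy)methyl]-3-methyl-9-(triethylsilyloxy)nona-3,7-dienal
Conditions: Dess–Martin periodinane, NaHCO3, CH2Cl2, 0 °C, used at once
Reagents that add atoms: none
Why: Buffered Dess–Martin oxidation again gives the non-conjugated aldehyde (C8) without olefin migration or silyl loss.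

Step 11
Reactants: 15 the C8 aldehyde
Product: 16 (4R,6E,9S,10Z)-9-(tert-butyldimethylsilyloxy)-10-[(tert-butyldimethylsilyloxy)methyl]-6-methyl-12-(triethylsilyloxy)dodeca-1,2,6,10-tetraen-4-ol
Conditions: (S,S)-N,N'-ditosyl-1,2-diphenylethane-1,2-diamine, BBr3, CH2Cl2, 0 °C to rt, volatiles removed; allenyltributylstannane, CH2Cl2, rt; 15, −78 °C; pH 7 buffer
Reagents that add atoms: allenyltributylstannane, C=C=C[Sn](CCCC)(CCCC)CCCC
Why: The B-propargyl diazaborolidine made in the flask transfers its C3 unit through a closed SE2' transition state at −78 °C (asymmetric allenylboration) to give the allenyl and not the homopropargyl carbinol, with the C2-symmetric (S,S)-controller directing Si-face attack to set 8R.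

Step 12
Reactants: 16 the allenyl carbinol
Product: 17 4-O-triethylsilyl ether of 16
Conditions: TESCl, imidazole, DMAP (cat.), CH2Cl2, 0 °C to rt
Reagents that add atoms: triethylsilyl chloride, CC[Si](Cl)(CC)CC
Why: Silylation gives a C8 oxygen substituent that is a poor leaving group for step 14 and can be removed before the TBS ethers.

Step 13
Reactants: 17 4-O-triethylsilyl ether of 16
Product: 18 (2Z,4S,6E,9R)-4-(tert-butyldimethylsilyloxy)-3-[(tert-butyldimethylsilyloxy)methyl]-7-methyl-9-(triethylsilyloxy)dodeca-2,6,10,11-tetraenal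
Conditions: (COCl)2, DMSO, CH2Cl2, −78 to −30 °C; Et3N, −78 °C to 0 °C
Reagents that add atoms: none
Why: Under Swern conditions the activated sulfoxide cleaves and oxidises the unhindered primary TES ether directly while the secondary TES and the TBS ethers persist, and the low temperature preserves the Z-enal geometry.

Step 14
Reactants: 18 the allenyl (Z)-enal
Product: 22 3β,15-bis(tert-butyldimethylsilyloxy)-8β-(triethylsilyloxy)germacra-1(10)E,4Z,11(13)-trien-12,6α-olide (6βH,7αH), via nickelalactone 19 (not isolated), via nickel alkoxide carboxylate 20 (not isolated), via hydroxy acid 21 (not isolated)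
Conditions: Ni(cod)2 (2 equiv), DBU (4 equiv), CO2 (1 atm), THF, 0 °C, slow addition of 18 (final 2 mM), then rt; cold 0.5 M HCl; crude 21, DCC, DMAP (cat.), CH2Cl2, 0 °C
Reagents that add atoms: carbon dioxide, O=C=O
Why: Proposed new method: DBU-ligated zerovalent nickel couples CO2 oxidatively with the terminal C11=C13 π-bond of the allene, the carbon–carbon bond forming at the central allene carbon (C11–C12), to give nickelalactone 19, an η1/η3-allylnickel carboxylate whose substituted terminus C7 then adds to the tethered C6 aldehyde through a closed six-membered transition state (C6–C7) to give 20; protonolysis frees γ-hydroxy acid 21 and the carbodiimide closes the lactone. The closest known reaction types are the nickel-promoted sequential addition of CO2 and an aldehyde to a terminal allene (intermolecular, same regiochemistry) and the closure of ten-membered germacrane rings by intramolecular allyl-metal addition to an aldehyde; what is new is their merger, the macrocyclic setting and the enal acceptor. The ten-membered carbocycle closes by intramolecular γ-selective (SE2') carbonyl allylation, formally 10-exo-trig at C6, and the five-membered lactone by 5-exo-trig acyl substitution of O6 at C12. C6 and C7 are set together: the allylnickel isomers interconvert by η3–η1–η3 slippage and should drain through the chair in which C5 and C8 are both equatorial, which gives the anti adduct and hence the trans (6βH,7αH) fusion, while the face of C7 is chosen by the C8 stereocentre, H8 lying in the allyl plane to avoid allylic strain and C6 bonding anti to the C8–C9 bond. The step needs carboxylation to outrun direct nickel-mediated allene–aldehyde coupling (large excess of CO2, poorly coordinating β,β-disubstituted enal), 1,2- rather than 1,4-addition (fully substituted C4, cyclic transition state), ring closure rather than oligomerisation (high dilution, the Z-C4=C5 and E-C1=C10 olefins pre-bend the tether) and retention of the C8 oxygen on the allylnickel (a silyl ether, not the ester, as a poor leaving group).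

Step 15
Reactants: 22 the tris-silylated lactone
Product: 23 3β,15-bis(tert-butyldimethylsilyloxy)-8β-hydroxygermacra-1(10)E,4Z,11(13)-trien-12,6α-olide
Conditions: PPTS (cat.), MeOH–CH2Cl2, 0 °C
Reagents that add atoms: none
Why: Mild acid-catalysed methanolysis removes the TES ether much faster than the bulkier TBS ethers, and no acid-sensitive epoxide is present yet.

Step 16
Reactants: 23 the 8β-alcohol
Product: 24 3β,15-bis(tert-butyldimethylsilyloxy)-8β-isobutyryloxygermacra-1(10)E,4Z,11(13)-trien-12,6α-olide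
Conditions: isobutyric anhydride, DMAP (cat.), Et3N, CH2Cl2, 0 °C to rt
Reagents that add atoms: isobutyric anhydride, CC(C)C(=O)OC(=O)C(C)C
Why: DMAP-catalysed acylation esterifies the only free hydroxyl with retention at C8.

Step 17
Reactants: 24 the 8β-isobutyrate
Product: 25 1β,10α-epoxy-3β,15-bis(tert-butyldimethylsilyloxy)-8β-isobutyryloxygermacra-4Z,11(13)-dien-12,6α-olide
Conditions: mCPBA (1.05 equiv), CH2Cl2, −20 to 0 °C
Reagents that add atoms: 3-chloroperoxybenzoic acid, O=C(OO)c1cccc(Cl)c1
Why: The Prilezhaev epoxidation selects the only electron-rich olefin (C4=C5 is deactivated by two allylic oxygens, C11=C13 by the carbonyl), and because the E-olefin stands perpendicular to the ring with C14 on the β face the peracid reaches only its outer face, which should give the 1β,10α-epoxide (1R,10R).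

Step 18
Reactants: 25 the bis-silylated epoxide
Product: 26 1β,10α-epoxy-3β,15-dihydroxy-8β-isobutyryloxygermacra-4Z,11(13)-dien-12,6α-olide (1R,3S,6R,7R,8R,10R)
Conditions: HF·pyridine, excess pyridine, THF, 0 °C to rt
Reagents that add atoms: none
Why: Buffered fluoride-driven desilylation frees both allylic alcohols without basic or strongly acidic conditions, so the epoxide, the ester and the α-methylene lactone should survive.

Compound list
1 | but-2-yne-1,4-diol | OCC#CCO | starting material
2 | 4-(tert-butyldimethylsilyloxy)but-2-yn-1-ol | CC(C)(C)[Si](C)(C)OCC#CCO | intermediate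
3 | sodium cyclic alkenylaluminate (five-membered O–Al–C4=C5–C6 ring) | [Na+].COCCO[Al-]1(OCCOC)OCC=C1CO[Si](C)(C)C(C)(C)C | intermediate
4 | (Z)-4-(tert-butyldimethylsilyloxy)-3-iodobut-2-en-1-ol | OC/C=C(/CO[Si](C)(C)C(C)(C)C)I | intermediate
5 | fragment A, (Z)-4-(tert-butyldimethylsilyloxy)-3-iodo-1-(triethylsilyloxy)but-2-ene | CC[Si](CC)(CC)OC/C=C(/CO[Si](C)(C)C(C)(C)C)I | intermediate
6 | but-3-yn-1-ol | C#CCCO | starting material
7 | 1-[(but-3-yn-1-yloxy)methyl]-4-methoxybenzene | C#CCCOCc1ccc(OC)cc1 | intermediate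
8 | (E)-alkenyldimethylalane | C[Al](C)/C=C(\C)CCOCc1ccc(OC)cc1 | intermediate
9 | lithium (E)-alkenyl(butyl)dimethylalanate | [Li+].CCCC[Al-](C)(C)/C=C(\C)CCOCc1ccc(OC)cc1 | intermediate
10 | (E)-6-(4-methoxybenzyloxy)-4-methylhex-3-en-1-ol | OCC/C=C(\C)CCOCc1ccc(OC)cc1 | intermediate
11 | fragment B, (E)-6-(4-methoxybenzyloxy)-4-methylhex-3-enal | O=CC/C=C(\C)CCOCc1ccc(OC)cc1 | intermediate
12 | (2Z,4S,6E)-3-[(TBSO)methyl]-9-(PMBO)-7-methyl-1-(TESO)nona-2,6-dien-4-ol | CC[Si](CC)(CC)OC/C=C(/CO[Si](C)(C)C(C)(C)C)[C@@H](O)C/C=C(\C)CCOCc1ccc(OC)cc1 | intermediate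
13 | 4-O-TBS ether of 12 | CC[Si](CC)(CC)OC/C=C(/CO[Si](C)(C)C(C)(C)C)[C@@H](O[Si](C)(C)C(C)(C)C)C/C=C(\C)CCOCc1ccc(OC)cc1 | intermediate
14 | (3E,6S,7Z)-6-(TBSO)-7-[(TBSO)methyl]-3-methyl-9-(TESO)nona-3,7-dien-1-ol | CC[Si](CC)(CC)OC/C=C(/CO[Si](C)(C)C(C)(C)C)[C@@H](O[Si](C)(C)C(C)(C)C)C/C=C(\C)CCO | intermediate
15 | (3E,6S,7Z)-6-(TBSO)-7-[(TBSO)methyl]-3-methyl-9-(TESO)nona-3,7-dienal | CC[Si](CC)(CC)OC/C=C(/CO[Si](C)(C)C(C)(C)C)[C@@H](O[Si](C)(C)C(C)(C)C)C/C=C(\C)CC=O | intermediate
16 | (4R,6E,9S,10Z)-9-(TBSO)-10-[(TBSO)methyl]-6-methyl-12-(TESO)dodeca-1,2,6,10-tetraen-4-ol | CC[Si](CC)(CC)OC/C=C(/CO[Si](C)(C)C(C)(C)C)[C@@H](O[Si](C)(C)C(C)(C)C)C/C=C(\C)C[C@@H](O)C=C=C | intermediate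
17 | 4-O-TES ether of 16 | CC[Si](CC)(CC)OC/C=C(/CO[Si](C)(C)C(C)(C)C)[C@@H](O[Si](C)(C)C(C)(C)C)C/C=C(\C)C[C@@H](O[Si](CC)(CC)CC)C=C=C | intermediate
18 | (2Z,4S,6E,9R)-4-(TBSO)-3-[(TBSO)methyl]-7-methyl-9-(TESO)dodeca-2,6,10,11-tetraenal | O=C/C=C(/CO[Si](C)(C)C(C)(C)C)[C@@H](O[Si](C)(C)C(C)(C)C)C/C=C(\C)C[C@@H](O[Si](CC)(CC)CC)C=C=C | intermediate
19 | nickelalactone (Ni–C13, C11–C12, DBU ligands omitted) | O=C/C=C(/CO[Si](C)(C)C(C)(C)C)[C@@H](O[Si](C)(C)C(C)(C)C)C/C=C(\C)C[C@@H](O[Si](CC)(CC)CC)C=C1C[Ni]OC1=O | intermediate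
20 | ten-membered carbocycle as divalent nickel O6-alkoxide C12-carboxylate chelate (DBU ligands omitted) | C=C1C(=O)O[Ni]O[C@@H]2/C=C(/CO[Si](C)(C)C(C)(C)C)[C@@H](O[Si](C)(C)C(C)(C)C)C/C=C(\C)C[C@@H](O[Si](CC)(CC)CC)[C@@H]12 | intermediate
21 | 6α-hydroxy-3β,15-bis(TBSO)-8β-(TESO)germacra-1(10)E,4Z,11(13)-trien-12-oic acid | C=C(C(=O)O)[C@H]1[C@H](O)/C=C(/CO[Si](C)(C)C(C)(C)C)[C@@H](O[Si](C)(C)C(C)(C)C)C/C=C(\C)C[C@H]1O[Si](CC)(CC)CC | intermediate
22 | 3β,15-bis(TBSO)-8β-(TESO)germacra-1(10)E,4Z,11(13)-trien-12,6α-olide | C=C1C(=O)O[C@@H]2/C=C(/CO[Si](C)(C)C(C)(C)C)[C@@H](O[Si](C)(C)C(C)(C)C)C/C=C(\C)C[C@@H](O[Si](CC)(CC)CC)[C@@H]12 | intermediate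
23 | 3β,15-bis(TBSO)-8β-hydroxygermacra-1(10)E,4Z,11(13)-trien-12,6α-olide | C=C1C(=O)O[C@@H]2/C=C(/CO[Si](C)(C)C(C)(C)C)[C@@H](O[Si](C)(C)C(C)(C)C)C/C=C(\C)C[C@@H](O)[C@@H]12 | intermediate
24 | 3β,15-bis(TBSO)-8β-isobutyryloxygermacra-1(10)E,4Z,11(13)-trien-12,6α-olide | C=C1C(=O)O[C@@H]2/C=C(/CO[Si](C)(C)C(C)(C)C)[C@@H](O[Si](C)(C)C(C)(C)C)C/C=C(\C)C[C@@H](OC(=O)C(C)C)[C@@H]12 | intermediate
25 | 1β,10α-epoxy-3β,15-bis(TBSO)-8β-isobutyryloxygermacra-4Z,11(13)-dien-12,6α-olide | C=C1C(=O)O[C@@H]2/C=C(/CO[Si](C)(C)C(C)(C)C)[C@@H](O[Si](C)(C)C(C)(C)C)C[C@H]3O[C@]3(C)C[C@@H](OC(=O)C(C)C)[C@@H]12 | intermediate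
26 | CNP0219050.1, 1β,10α-epoxy-3β,15-dihydroxy-8β-isobutyryloxygermacra-4Z,11(13)-dien-12,6α-olide | C=C1C(=O)O[C@@H]2/C=C(/CO)[C@@H](O)C[C@H]3O[C@]3(C)C[C@@H](OC(=O)C(C)C)[C@@H]12 | target

Total step count: 18. Longest linear sequence: 15 (steps 1–3 or 4–6, then steps 7–18).

Steps most likely to fail

1. Step 14. Several processes could compete with the carboxylative ring closure:
- oligomerisation, or direct nickel-mediated allene–aldehyde coupling;
- base-induced Z/E drift of the enal;
- loss of the C8 oxygen from the allylnickel;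
- poor facial selectivity at C7.

2. Step 17. Facial selectivity could be poor if the ring also populates the conformer with C14 on the α face, and C4=C5 could be over-oxidised. The fallback moves the epoxidation before ring closure and puts it under reagent control. It sets out from 17 and returns at 25.
- Shi epoxidation (D-fructose-derived ketone, Oxone, K2CO3 buffer, MeCN–dimethoxymethane–water, 0 °C) should attack the trisubstituted C1=C10 olefin faster than the deactivated C4=C5 olefin and the monosubstituted allene, giving the (R,R)-epoxide F1.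
- Swern oxidation as in step 13 gives the epoxy enal F2.
- The nickel/CO2 closure of step 14 gives the epoxy lactone F3.
- TES removal as in step 15 gives the epoxy alcohol F4.
- Acylation as in step 16 gives 25.

3. Step 7. Ligand control could be low with the hindered trisubstituted alkenylchromium, giving a C3 epimer mixture. The fallback separates bond formation from stereocontrol; it sets out from 12 (as the epimer mixture from a ligand-free coupling) and returns at 12. Dess–Martin oxidation gives the cross-conjugated enone F5. Corey–Bakshi–Shibata reduction ((R)-methyl oxazaborolidine, BH3·SMe2, toluene, −30 °C), with the branched alkenyl group as the large substituent, should return the 3S alcohol 12.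

Further compounds
F1 | step 17 | (1R,10R)-epoxide of 17 | CC[Si](CC)(CC)OC/C=C(/CO[Si](C)(C)C(C)(C)C)[C@@H](O[Si](C)(C)C(C)(C)C)C[C@H]1O[C@]1(C)C[C@@H](O[Si](CC)(CC)CC)C=C=C
F2 | step 17 | (1R,10R)-epoxy allenyl (Z)-enal | O=C/C=C(/CO[Si](C)(C)C(C)(C)C)[C@@H](O[Si](C)(C)C(C)(C)C)C[C@H]1O[C@]1(C)C[C@@H](O[Si](CC)(CC)CC)C=C=C
F3 | step 17 | 1β,10α-epoxy-3β,15-bis(TBSO)-8β-(TESO)germacra-4Z,11(13)-dien-12,6α-olide | C=C1C(=O)O[C@@H]2/C=C(/CO[Si](C)(C)C(C)(C)C)[C@@H](O[Si](C)(C)C(C)(C)C)C[C@H]3O[C@]3(C)C[C@@H](O[Si](CC)(CC)CC)[C@@H]12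
F4 | step 17 | 1β,10α-epoxy-3β,15-bis(TBSO)-8β-hydroxygermacra-4Z,11(13)-dien-12,6α-olide | C=C1C(=O)O[C@@H]2/C=C(/CO[Si](C)(C)C(C)(C)C)[C@@H](O[Si](C)(C)C(C)(C)C)C[C@H]3O[C@]3(C)C[C@@H](O)[C@@H]12
F5 | step 7 | (2Z,6E)-3-[(TBSO)methyl]-9-(PMBO)-7-methyl-1-(TESO)nona-2,6-dien-4-one | CC[Si](CC)(CC)OC/C=C(/CO[Si](C)(C)C(C)(C)C)C(=O)C/C=C(\C)CCOCc1ccc(OC)cc1
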